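**Retrosynthetic overview**

1. Target 27 ⇐ α‑face epoxidation of the C9=C11 alkene and hydrolysis of a methyl acetal ⇐ diacetate ⇐ hydride reduction of a ring‑A 1,2‑dione (both hydrides anti to the axial C4/C10 methyls).
2. Oxepane (O, C6, C5, C10, C9, C8, C7) ⇐ two‑atom ring expansion of a tetrahydrofuran (O, C7, C8, C9, C6) fused to a cyclobutane (C6, C9, C10, C5). The enabling feature is the β‑alkoxy ketone O–C6–C9–C11=O: its C6–C9 bond is shared by the five‑ and four‑membered rings and stands axial on ring C, so Lewis‑acid retro‑aldol cleavage inserts C5–C10 into the ether ring.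
3. Cyclobutane ⇐ silicon‑tethered (O on C15 to O on C2) enone–alkene [2+2] photocycloaddition of a 6‑hydroxy‑2,4,4‑trimethylcyclohexenone (ring A) onto the dihydrofuranone C6=C9 bond; this sets C10 and joins ring A to rings C/D.
4. Dihydrofuranone ⇐ O→C formyl transfer/cyclodehydration on a bicyclo[3.2.1]octan‑3‑one; ring C ⇐ intramolecular allylsilane conjugate addition onto the ring‑D cyclopentenone; C8 ⇐ asymmetric phase‑transfer alkylation of tert‑butyl 2‑oxocyclopentanecarboxylate.
5. Ring order: D (purchased) → C → fused dihydrofuran → cyclobutane with ring A (purchased) → oxepane by ring expansion → epoxide.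

Key step: step 14

**Remarks**

- Locants in the text follow the diterpenoid numbering of the target: ring A = C1–C5 and C10 (acetoxy carbons C1, C2; gem‑dimethyl C4; methyl C20 on C10); lactol carbon C6; OCH2 = C7; quaternary C8; epoxide carbons C9, C11; then C12, C13, C14; ketone C15; C16 bearing methyl C17. α is the face of C20; β is the face of the C15–C16 bridge; endo means syn to the three‑carbon bridge C9–C11–C12.
- Assumption: the catalyst antipodes in steps 1 and 11 are those that deliver the (S)‑ and (R)‑configurations drawn.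
- Assumption: the carbinol centre C15 (7–22), C2 in 16–22 and C5 in 18 are drawn as expected; all three are erased or re‑set later. The acetal carbon in 22–25 is drawn as the anomer corresponding to the target lactol.

**Route**

Step 1
Reactants: 1 tert‑butyl 2‑oxocyclopentane‑1‑carboxylate; 2 2‑(chloromethyl)‑3‑(trimethylsilyl)prop‑1‑ene
Product: 3 tert‑butyl (S)‑2‑oxo‑1‑{2‑[(trimethylsilyl)methyl]prop‑2‑en‑1‑yl}cyclopentane‑1‑carboxylate
Conditions: chiral binaphthyl‑derived N‑spiro quaternary ammonium bromide (1 mol%), CsOH·H2O, toluene, −40 °C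
Reagents that add atoms: none
Why: Asymmetric phase‑transfer C‑alkylation of a cyclic β‑keto ester, in which the chiral ammonium enolate ion pair exposes one enolate face to the allylic chloride and sets the quaternary carbon (future C8) as (S); the allylsilane is inert to the base.

Step 2
Reactants: 3
Product: 4 tert‑butyl (1S)‑3‑methyl‑2‑oxo‑1‑{2‑[(trimethylsilyl)methyl]prop‑2‑en‑1‑yl}cyclopentane‑1‑carboxylate (both C3 epimers)
Conditions: LDA, THF, −78 °C; MeI, −78 → −20 °C
Reagents that add atoms: iodomethane, CI
Why: Kinetic enolate methylation; C8 is quaternary, so only the α′‑carbon (future C16) can be deprotonated, and its configuration is irrelevant because it becomes trigonal in step 3.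

Step 3
Reactants: 4
Product: 5 tert‑butyl (S)‑3‑methyl‑2‑oxo‑1‑{2‑[(trimethylsilyl)methyl]prop‑2‑en‑1‑yl}cyclopent‑3‑ene‑1‑carboxylate
Conditions: LDA, THF, −78 → −40 °C; PhS(Cl)=N‑t‑Bu, −78 → 23 °C
Reagents that add atoms: none
Why: Mukaiyama dehydrogenation (S‑sulfinimidoylation of the enolate, then syn‑elimination of the sulfenamide) should give the conjugated 2‑methylcyclopentenone without touching the allylsilane, C16 being the only enolisable position.

Step 4
Reactants: 5
Product: 6 tert‑butyl 6‑endo‑methyl‑3‑methylidene‑7‑oxobicyclo[3.2.1]octane‑1‑carboxylate (C8, C13, C16 as in 27)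
Conditions: EtAlCl2, CH2Cl2, −78 °C; sat. aq. NH4Cl at −78 °C
Reagents that add atoms: none
Why: Intramolecular Hosomi–Sakurai reaction, in which the Lewis‑acid‑activated enone is attacked at its β‑carbon C13 by the allylsilane terminus in a 6‑exo closure possible only on the face of the tether (so C8 fixes C13), and cold protonation of the aluminium enolate from the open exo face should place the C16 methyl endo; Lewis acids favour 1,4‑ over 1,2‑addition of allylsilanes to enones.

Step 5
Reactants: 6
Product: 7 1‑(hydroxymethyl)‑6‑endo‑methyl‑3‑methylidenebicyclo[3.2.1]octan‑7‑endo‑ol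
Conditions: LiAlH4, THF, −78 → 40 °C; Rochelle salt
Reagents that add atoms: none
Why: Hydride reduction of the ketone (exo attack, endo alcohol; re‑oxidised in step 18) and of the tert‑butyl ester to the primary alcohol that carries C7, the cold start avoiding epimerisation at C16.

Step 6
Reactants: 7
Product: 8 (7‑endo‑hydroxy‑6‑endo‑methyl‑3‑methylidenebicyclo[3.2.1]octan‑1‑yl)methyl formate
Conditions: HCO2Ac, pyridine, CH2Cl2, −20 °C
Reagents that add atoms: acetic formic anhydride, CC(=O)OC=O
Why: Chemoselective acylation, the primary alcohol being formylated much faster than the endo secondary alcohol next to the quaternary bridgehead.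

Step 7
Reactants: 8
Product: 9 {7‑endo‑[(tert‑butyldimethylsilyl)oxy]‑6‑endo‑methyl‑3‑methylidenebicyclo[3.2.1]octan‑1‑yl}methyl formate
Conditions: TBSOTf, 2,6‑lutidine, CH2Cl2, 0 °C
Reagents that add atoms: tert‑butyldimethylsilyl trifluoromethanesulfonate, CC(C)(C)[Si](C)(C)OS(=O)(=O)C(F)(F)F
Why: Silyl triflate silylation of the hindered secondary alcohol, so that only the formate oxygen neighbours the enolate of step 9.

Step 8
Reactants: 9
Product: 10 {7‑endo‑[(tert‑butyldimethylsilyl)oxy]‑6‑endo‑methyl‑3‑oxobicyclo[3.2.1]octan‑1‑yl}methyl formate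
Conditions: O3, CH2Cl2, −78 °C; Me2S, −78 → 23 °C
Reagents that add atoms: ozone, [O-][O+]=O
Why: Ozonolysis with reductive work‑up; the exocyclic methylene is the only alkene and has served as a masked C11 ketone through steps 5–7.

Step 9
Reactants: 10
Product: 12 silyl‑protected tricyclic vinylogous ester (bicyclo[3.2.1]octan‑3‑one with a 2,3‑dihydrofuran fused on the C8–C9 bond: O–CH= on C9, OCH2 on C8; endo OTBS on C15, endo methyl on C16), via hydroxymethylene ketone 11 (not isolated)
Conditions: KHMDS, THF (high dilution), −78 → 0 °C; AcOH; then TsOH·H2O (cat.), PhH, 4 Å MS, 40 °C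
Reagents that add atoms: none
Why: Intramolecular Claisen‑type O→C formyl transfer, in which only the C9 enolate reaches the formate carbonyl through a five‑membered transition state, gives the 2‑hydroxymethylene ketone, whose acid‑catalysed condensation with the released C7 hydroxyl closes the dihydrofuran (5‑exo addition to the formyl carbon C6, then loss of water).

Step 10
Reactants: 12
Product: 13 tricyclic vinylogous ester with free endo hydroxyl on C15
Conditions: TBAF, AcOH, THF, 40 °C
Reagents that add atoms: none
Why: Fluoride cleavage of the silyl ether; the vinylogous ester should be stable to buffered fluoride.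

Step 11
Reactants: 14 2,4,4‑trimethylcyclohex‑2‑en‑1‑one
Product: 16 (R)‑6‑hydroxy‑2,4,4‑trimethylcyclohex‑2‑en‑1‑one, via silyl dienol ether 15 (not isolated)
Conditions: LDA, THF, −78 °C; TMSCl; then fructose‑derived ketone catalyst (Shi epoxidation), Oxone, K2CO3, MeCN/DMM/aq. buffer, 0 °C; citric acid, MeOH
Reagents that add atoms: potassium peroxymonosulfate, [K+].[O-]S(=O)(=O)OO; chlorotrimethylsilane, C[Si](C)(C)Cl (silyl group of 15 only)
Why: Kinetic α′‑enolisation and silylation, then Shi asymmetric epoxidation of the electron‑rich silyl enol ether bond (asymmetric Rubottom oxidation) under catalyst control of the face, the less nucleophilic second alkene of the diene being left.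

Step 12
Reactants: 13; 16
Product: 17 diisopropylsilylene bis‑ether linking the C15 oxygen of 13 to the carbinol oxygen of 16
Conditions: iPr2Si(OTf)2, 2,6‑lutidine, CH2Cl2, −78 °C, add 13; then 16, −78 → 0 °C
Reagents that add atoms: diisopropylsilyl bis(trifluoromethanesulfonate), CC(C)[Si](OS(=O)(=O)C(F)(F)F)(OS(=O)(=O)C(F)(F)F)C(C)C
Why: Sequential silylation of two alcohols by the bis‑triflate gives the unsymmetrical bis‑alkoxysilane, a temporary tether between the oxygen on C15 and the oxygen on C2.

Step 13
Reactants: 17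
Product: 18 silylene‑bridged cyclobutane photoadduct (cyclobutane C5–C6–C9–C10 fused to ring A, to the tetrahydrofuran and spiro‑like to ring C; C11 and C1 ketones)
Conditions: hν (350–366 nm, Pyrex/uranium filter), degassed CH2Cl2 (2 mM), 0 °C
Reagents that add atoms: none
Why: Intramolecular enone–alkene [2+2] photocycloaddition, in which the tether from the endo C15 oxygen should deliver the triplet enone to the β‑face of the C6=C9 bond with C1 next to C8; C5 bonds to the oxygen‑bearing C6 and C10 to C9 (through the 1,4‑diradical stabilised by both carbonyls), which sets C10 as in the target and leaves C6 axial on ring C, while C5 and C6 are re‑set later.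

Step 14
Reactants: 18
Product: 19 silylene‑bridged bis‑enol ether: 2,3‑dihydrooxepine (O–C6H=C5) fused to ring A, with the C9=C11 tert‑butyldimethylsilyl enol ether
Conditions: TBSOTf, 2,6‑di‑tert‑butyl‑4‑methylpyridine, CH2Cl2, −78 → 0 °C
Reagents that add atoms: tert‑butyldimethylsilyl trifluoromethanesulfonate, CC(C)(C)[Si](C)(C)OS(=O)(=O)C(F)(F)F
Why: O‑Silylation of the C11 ketone should make the C9–C6 bond of the alkoxy‑substituted (donor–acceptor) cyclobutane heterolyse, the ring‑oxygen lone pair pushing and the siloxycarbenium pulling, so that the tetrahydrofuran (O, C7, C8, C9, C6) becomes a seven‑membered oxocarbenium ring by taking in C5 and C10; loss of H‑5 to the hindered pyridine then gives the cyclic enol ether, and the carbonyl ends as the regiodefined C9=C11 silyl enol ether. The closest known reaction type is the retro‑aldol (de Mayo) fragmentation of 2‑alkoxycyclobutyl ketones and the Lewis‑acid ring opening of donor–acceptor cyclobutanes. No ring is closed: the oxepane arises by cleavage of the bond shared by the five‑ and four‑membered rings, a two‑atom ring expansion (5 → 7). No new stereocentre is formed; C10, set in step 13, is untouched, and C5 and C9 become trigonal (C5 is re‑set in step 17). The step needs cleavage of C9–C6 and not of C9–C10: only C6 carries a donor, and in the β‑face photoadduct C9–C6 is axial on ring C and thus parallel to the π system of the C11 carbonyl, whereas C9–C10 lies near the carbonyl plane and would leave an unstabilised cation beside the C1 ketone. Release of the cyclobutane strain and formation of the enol ether should make the opening irreversible.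

Step 15
Reactants: 19
Product: 20 alkenyl nonaflate (C9=C11–ONf) analogue of 19
Conditions: C4F9SO2F, Bu4N+ Ph3SiF2− (cat.), THF, 0 → 23 °C
Reagents that add atoms: nonafluorobutane‑1‑sulfonyl fluoride, O=S(=O)(F)C(F)(F)C(F)(F)C(F)(F)C(F)(F)F
Why: Fluoride‑catalysed exchange of the silyl enol ether for the alkenyl nonaflate (the liberated enolate is sulfonylated by the sulfonyl fluoride, which returns fluoride), so the C9=C11 regiochemistry fixed in step 14 is kept.

Step 16
Reactants: 20
Product: 21 silylene‑bridged diene (C9=C11 alkene, C5=C6 enol ether)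
Conditions: Pd(OAc)2 (cat.), PPh3, HCO2H, Et3N, DMF, 60 °C
Reagents that add atoms: none
Why: Palladium‑catalysed formate reduction of the alkenyl nonaflate (oxidative addition, hydride transfer from formate, reductive elimination) should give the C9=C11 alkene, the buffered medium sparing the enol ether and the silylene.

Step 17
Reactants: 21
Product: 22 methyl acetal diol (oxepane with OMe on C6, H‑5 β; free hydroxyls on C2 and C15; C1 ketone)
Conditions: CSA (cat.), MeOH/CH2Cl2, 0 → 23 °C
Reagents that add atoms: methanol, CO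
Why: Acid‑catalysed addition of methanol to the cyclic enol ether, in which protonation at C5 should come from the β‑face, opposite the axial methyls on C4 and C10 (also the expected thermodynamic outcome under these reversible conditions), and the oxocarbenium ion is trapped as the methyl acetal; the same acid methanolyses the silylene tether.

Step 18
Reactants: 22
Product: 23 diosphenol triketone (C1 ketone with C2 enol, C15 ketone, methyl acetal)
Conditions: Dess–Martin periodinane, NaHCO3, CH2Cl2, 0 → 23 °C
Reagents that add atoms: none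
Why: Dess–Martin oxidation of both secondary alcohols gives the C15 ketone and, from the α‑ketol, the 1,2‑dione that enolises to the diosphenol, which erases the C2 configuration brought in by the tether; the buffered conditions should not epimerise C16.

Step 19
Reactants: 23
Product: 24 cis‑1α,2α‑diol with C15 ketone
Conditions: NaBH4, CeCl3·7H2O, MeOH/THF, −78 → −40 °C
Reagents that add atoms: none
Why: Luche‑type borohydride reduction, in which the diosphenol/1,2‑dione and the derived α‑hydroxy ketone are far more electrophilic than the C15 ketone beside quaternary C8, and both hydrides should arrive from the β‑face, anti to the axial C10 and C4 methyls, giving the cis‑diol.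

Step 20
Reactants: 24
Product: 25 1α,2α‑diacetate
Conditions: Ac2O, DMAP, pyridine, 50 °C
Reagents that add atoms: acetic anhydride, CC(=O)OC(C)=O
Why: Acylation of both hindered secondary alcohols under nucleophilic catalysis; ketone, acetal and alkene are inert.

Step 21
Reactants: 25
Product: 26 lactol
Conditions: AcOH/THF/H2O, 40 °C
Reagents that add atoms: water, O
Why: Mild acid hydrolysis of the tetrahydropyranyl‑type mixed acetal to the lactol, which should settle in the more stable anomer while the acetates survive.

Step 22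
Reactants: 26
Product: 27 target
Conditions: dimethyldioxirane, acetone, −20 → 0 °C
Reagents that add atoms: dimethyldioxirane, CC1(C)OO1
Why: Epoxidation with a neutral dioxirane; the β‑face of the C9=C11 bond is covered by the C15–C16 bridge and its endo methyl, so oxygen should be delivered to the α‑face.

**Compound list**

1 | tert‑butyl 2‑oxocyclopentane‑1‑carboxylate | CC(C)(C)OC(=O)C1CCCC1=O | starting material
2 | 2‑(chloromethyl)‑3‑(trimethylsilyl)prop‑1‑ene | C[Si](C)(C)CC(=C)CCl | starting material
3 | tert‑butyl (S)‑2‑oxo‑1‑{2‑[(trimethylsilyl)methyl]prop‑2‑en‑1‑yl}cyclopentane‑1‑carboxylate | O=C(OC(C)(C)C)[C@]1(CC(=C)C[Si](C)(C)C)CCCC1=O | intermediate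
4 | tert‑butyl (1S)‑3‑methyl‑2‑oxo‑1‑{2‑[(trimethylsilyl)methyl]prop‑2‑en‑1‑yl}cyclopentane‑1‑carboxylate (C3 epimers) | O=C(OC(C)(C)C)[C@]1(CC(=C)C[Si](C)(C)C)CCC(C)C1=O | intermediate
5 | tert‑butyl (S)‑3‑methyl‑2‑oxo‑1‑{2‑[(trimethylsilyl)methyl]prop‑2‑en‑1‑yl}cyclopent‑3‑ene‑1‑carboxylate | O=C(OC(C)(C)C)[C@]1(CC(=C)C[Si](C)(C)C)CC=C(C)C1=O | intermediate
6 | tert‑butyl 6‑endo‑methyl‑3‑methylidene‑7‑oxobicyclo[3.2.1]octane‑1‑carboxylate | O=C(OC(C)(C)C)[C@@]12C[C@@H](CC(=C)C1)[C@@H](C)C2=O | intermediate
7 | 1‑(hydroxymethyl)‑6‑endo‑methyl‑3‑methylidenebicyclo[3.2.1]octan‑7‑endo‑ol | OC[C@@]12C[C@@H](CC(=C)C1)[C@@H](C)[C@H]2O | intermediate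
8 | (7‑endo‑hydroxy‑6‑endo‑methyl‑3‑methylidenebicyclo[3.2.1]octan‑1‑yl)methyl formate | O=COC[C@@]12C[C@@H](CC(=C)C1)[C@@H](C)[C@H]2O | intermediate
9 | {7‑endo‑[(tert‑butyldimethylsilyl)oxy]‑6‑endo‑methyl‑3‑methylidenebicyclo[3.2.1]octan‑1‑yl}methyl formate | O=COC[C@@]12C[C@@H](CC(=C)C1)[C@@H](C)[C@H]2O[Si](C)(C)C(C)(C)C | intermediate
10 | {7‑endo‑[(tert‑butyldimethylsilyl)oxy]‑6‑endo‑methyl‑3‑oxobicyclo[3.2.1]octan‑1‑yl}methyl formate | O=COC[C@@]12C[C@@H](CC(=O)C1)[C@@H](C)[C@H]2O[Si](C)(C)C(C)(C)C | intermediate
11 | 7‑endo‑[(tert‑butyldimethylsilyl)oxy]‑1‑(hydroxymethyl)‑2‑(hydroxymethylidene)‑6‑endo‑methylbicyclo[3.2.1]octan‑3‑one | OC[C@@]12C[C@@H](CC(=O)C1=CO)[C@@H](C)[C@H]2O[Si](C)(C)C(C)(C)C | intermediate (not isolated)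
12 | silyl‑protected tricyclic vinylogous ester (dihydrofuran fused on C8–C9, C11 ketone, endo OTBS on C15, endo methyl on C16) | O1C[C@@]23C[C@@H](CC(=O)C2=C1)[C@@H](C)[C@H]3O[Si](C)(C)C(C)(C)C | intermediate
13 | tricyclic vinylogous ester with free endo hydroxyl on C15 | O1C[C@@]23C[C@@H](CC(=O)C2=C1)[C@@H](C)[C@H]3O | intermediate
14 | 2,4,4‑trimethylcyclohex‑2‑en‑1‑one | CC1=CC(C)(C)CCC1=O | starting material
15 | trimethyl[(2,4,4‑trimethylcyclohexa‑2,6‑dien‑1‑yl... 1,5‑dienyl)oxy]silane, i.e. the 2‑silyloxy diene of 14 | CC1=CC(C)(C)CC=C1O[Si](C)(C)C | intermediate (not isolated)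
16 | (R)‑6‑hydroxy‑2,4,4‑trimethylcyclohex‑2‑en‑1‑one | O=C1[C@H](O)CC(C)(C)C=C1C | intermediate
17 | diisopropylsilylene bis‑ether of 13 (C15 oxygen) and 16 | O1C[C@@]23C[C@@H](CC(=O)C2=C1)[C@@H](C)[C@H]3O[Si](C(C)C)(C(C)C)O[C@@H]1CC(C)(C)C=C(C)C1=O | intermediate
18 | silylene‑bridged cyclobutane photoadduct (β‑face adduct, C1 beside C8, H‑5 cis to C20) | O=C1[C@H]2CC(C)(C)[C@@H]3[C@@H]4OC[C@@]56C[C@@H](CC(=O)[C@]54[C@@]31C)[C@@H](C)[C@H]6O[Si](C(C)C)(C(C)C)O2 | intermediate
19 | silylene‑bridged bis‑enol ether (dihydrooxepine; C9=C11 OTBS enol ether) | O=C1[C@H]2CC(C)(C)C3=COC[C@@]45C[C@@H](CC(O[Si](C)(C)C(C)(C)C)=C4[C@@]31C)[C@@H](C)[C@H]5O[Si](C(C)C)(C(C)C)O2 | intermediate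
20 | alkenyl nonaflate analogue of 19 | O=C1[C@H]2CC(C)(C)C3=COC[C@@]45C[C@@H](CC(OS(=O)(=O)C(F)(F)C(F)(F)C(F)(F)C(F)(F)F)=C4[C@@]31C)[C@@H](C)[C@H]5O[Si](C(C)C)(C(C)C)O2 | intermediate
21 | silylene‑bridged diene (C9=C11 alkene, C5=C6 enol ether) | O=C1[C@H]2CC(C)(C)C3=COC[C@@]45C[C@@H](CC=C4[C@@]31C)[C@@H](C)[C@H]5O[Si](C(C)C)(C(C)C)O2 | intermediate
22 | methyl acetal diol (C1 ketone, 2β‑OH, 15‑OH, H‑5 β) | O=C1[C@H](O)CC(C)(C)[C@H]2[C@H](OC)OC[C@@]34C[C@@H](CC=C3[C@@]21C)[C@@H](C)[C@H]4O | intermediate
23 | diosphenol triketone (C1 ketone/C2 enol, C15 ketone, methyl acetal) | O=C1C(O)=CC(C)(C)[C@H]2[C@H](OC)OC[C@@]34C[C@@H](CC=C3[C@@]21C)[C@@H](C)C4=O | intermediate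
24 | cis‑1α,2α‑diol, C15 ketone, methyl acetal | O[C@H]1CC(C)(C)[C@H]2[C@H](OC)OC[C@@]34C[C@@H](CC=C3[C@]2(C)[C@H]1O)[C@@H](C)C4=O | intermediate
25 | 1α,2α‑diacetate, methyl acetal | CC(=O)O[C@H]1CC(C)(C)[C@H]2[C@H](OC)OC[C@@]34C[C@@H](CC=C3[C@]2(C)[C@H]1OC(C)=O)[C@@H](C)C4=O | intermediate
26 | lactol (9,11‑alkene) | CC(=O)O[C@H]1CC(C)(C)[C@H]2[C@H](O)OC[C@@]34C[C@@H](CC=C3[C@]2(C)[C@H]1OC(C)=O)[C@@H](C)C4=O | intermediate
27 | CNP0210140.1 | CC(=O)O[C@H]1CC(C)(C)[C@H]2[C@H](O)OC[C@@]34C[C@@H](C[C@H]5O[C@]53[C@]2(C)[C@H]1OC(C)=O)[C@@H](C)C4=O | target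

**Step count and risks**

Total: 22 steps. Longest linear sequence: 21 steps (steps 1–10 and 12–22); step 11 is a one‑step branch.

Three steps most likely to fail:

Step 13. The tethered enone may not reach the crowded β‑face in a reactive conformation, so that decay of the twisted enone triplet, crossed closure or loss of the silylene outruns the cycloaddition. Fallback (ester‑templated enone–alkene photocycloaddition with a different linker): the route is left at 13 and 16. Oxalyl chloride and pyridine give the mixed oxalate F1, whose longer planar linker changes the approach geometry. Irradiation as in step 13 should give the oxalate‑bridged cyclobutane F2. Potassium carbonate in methanol at 0 °C removes the oxalate to give the cyclobutane diol F3, and diisopropylsilyl bis(triflate)/2,6‑lutidine closes the silylene, which returns to the route at 18.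

Step 4. The allylsilane may add 1,2 to the ring‑D carbonyl (five‑membered closure) or be protodesilylated, and the enolate may equilibrate so that C16 is protonated without control. Fallback (radical instead of cationic closure): from 5, N‑bromosuccinimide (CH2Cl2, propylene oxide, −78 °C) effects bromodesilylation with allylic transposition to the allylic bromide F4. Tributyltin hydride/AIBN (benzene, 80 °C, slow addition) generates the allyl radical, which cannot add to the carbonyl and should close 6‑exo onto the enone β‑carbon. Hydrogen‑atom transfer to the α‑keto radical from the exo face gives 6, where the route is rejoined.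

Step 22. Facial selectivity may be poor or reversed, because the α‑face of the alkene is flanked by the axial C20 methyl on C10 while the β‑face is covered by the C15–C16 bridge.

**Further compounds**

F1 | step 13 | mixed oxalate of 13 (C15 oxygen) and 16 | O1C[C@@]23C[C@@H](CC(=O)C2=C1)[C@@H](C)[C@H]3OC(=O)C(=O)O[C@@H]1CC(C)(C)C=C(C)C1=O
F2 | step 13 | oxalate‑bridged cyclobutane photoadduct | O=C1[C@H]2CC(C)(C)[C@@H]3[C@@H]4OC[C@@]56C[C@@H](CC(=O)[C@]54[C@@]31C)[C@@H](C)[C@H]6OC(=O)C(=O)O2
F3 | step 13 | cyclobutane diol (free hydroxyls on C2 and C15) | O=C1[C@H](O)CC(C)(C)[C@@H]2[C@@H]3OC[C@@]45C[C@@H](CC(=O)[C@]43[C@@]21C)[C@@H](C)[C@H]5O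
F4 | step 4 | tert‑butyl (S)‑1‑[2‑(bromomethyl)prop‑2‑en‑1‑yl]‑3‑methyl‑2‑oxocyclopent‑3‑ene‑1‑carboxylate | O=C(OC(C)(C)C)[C@]1(CC(=C)CBr)CC=C(C)C1=O
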